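**Plan**

- Carotenoid locants are used: ring B is the dihydroxy ring (C1–C6), ring A the hydroxycyclohexenylidene ring (primed). The polyene is cut at C15–C15' (Stille), at C10=C11 and C10'=C11' (Horner–Wadsworth–Emmons with the C5 phosphonates 17 and 18), at C8=C9 and C8'=C9' (Wittig), at C7–C8 (carbonylation of an enol triflate) and at C6'=C7' (ethynylation, Meyer–Schuster). Ring B is cut at C1–C2 and C4–C5.
- Enabling feature: in ring B the C3 oxygen sits between two CH2 groups and 1,3 to the tertiary C5 carbinol, and the gem-dimethyl carbon C1 is β to C5 through C6. With C3 as a ketone, C2–C3–C4 is acetone, C5 is an aldol acceptor and C1 a Michael terminus, so acetone and an α-ethoxycarbonyl mesityl oxide (C1, C6, C5, ester C7) close the ring in one Michael/aldol [3+3] annulation.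
- Forward: Knoevenagel → annulation (ring B, both fully substituted carbons) → directed reduction, silylation → C7 aldehyde → E enol triflate → enal → dienal → C20 stannane. In parallel: actinol → ring A enone → ethynyl carbinol → enal → dienal → C20 iodide. Then Stille union and desilylation.
- Stereochemistry: C5 from the proline-controlled aldol closure; C3 relayed from C5 by hydroxyl-directed anti reduction; C3' from (4R,6R)-actinol. Alkene geometry comes from E-selective Wittig and Horner–Wadsworth–Emmons steps, syn-hydrostannation, a geometry-defined enol triflate and stereoretentive palladium couplings.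

Key step: step 2

Remark: (4R,6R)-actinol and (E)-3-methylpent-2-en-4-yn-1-ol are taken as commercial. The ester-bearing carbon of 5–9 is drawn as the expected cis-hydroxy ester epimer; either epimer converges at step 7.

**Ring B half**

Step 1
Reactants: 1 ethyl acetoacetate; 2 acetone
Product: 3 ethyl 2-acetyl-3-methylbut-2-enoate
Conditions: TiCl4, pyridine, THF, 0 °C → rt
Reagents that add atoms: none
Why: Knoevenagel condensation under Lehnert conditions, in which TiCl4 activates the ketone and the titanium enolate of the β-keto ester condenses and dehydrates irreversibly, should give the tetrasubstituted alkylidene acetoacetate that holds C1, C6, C5 and C7 of ring B.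

Step 2
Reactants: 3 ethyl 2-acetyl-3-methylbut-2-enoate; 2 acetone (also co-solvent)
Product: 5 ethyl (1R,2S)-2-hydroxy-2,6,6-trimethyl-4-oxocyclohexane-1-carboxylate, via diketo ester 4 (not isolated)
Conditions: (S)-proline (30 mol %), acetone/DMSO (1:4), rt → 40 °C
Reagents that add atoms: none
Why: Proposed new method: the enamine from (S)-proline and acetone adds in conjugate fashion to the gem-dimethyl terminus of the doubly activated alkene of 3 (first bond, quaternary C1), tautomerisation gives diketo ester 4, and the enamine of its new methyl ketone then attacks the ester-activated acetyl carbonyl (second bond, C4–C5) before hydrolysis returns the catalyst. The closest known reaction types are amine-catalysed Michael additions of ketones to alkylidene 1,3-dicarbonyl compounds and the Hajos–Parrish–Eder–Sauer–Wiechert ketol cyclisation, and 4 is also the intermediate of the classical base-mediated annulation of ethyl acetoacetate with mesityl oxide, which closes with this regiochemistry; new here is the enamine addition to a fully substituted alkene carbon combined with catalyst control over a tertiary carbinol. The six-membered ring closes by a 6-(enolendo)-exo-trig aldol addition through a chair. The C5 carbinol centre is catalyst-controlled: in the Houk–List arrangement (anti enamine, carboxylic acid hydrogen-bonded to the acetyl oxygen, acetyl methyl equatorial, oxygen axial) (S)-proline is predicted to expose the face that gives the (2S) carbinol of 5, while the ester-bearing carbon equilibrates through the β-keto ester enol of 4, is expected to end equatorial and cis to the hydroxyl, and is erased at step 7. The step needs conjugate addition to win over γ-deprotonation or enamino ester formation of 3, attack by the acetone-derived methyl instead of the acetyl methyl, and survival of the β-ketol; the neutral enamine manifold, the higher electrophilicity of the ester-flanked ketone and the absence of acid, base or heat should secure these.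

Step 3
Reactants: 5 ethyl (1R,2S)-2-hydroxy-2,6,6-trimethyl-4-oxocyclohexane-1-carboxylate
Product: 6 ethyl (1R,2S,4R)-2,4-dihydroxy-2,6,6-trimethylcyclohexane-1-carboxylate
Conditions: Me4NBH(OAc)3, MeCN/AcOH (1:1), −30 °C
Reagents that add atoms: none
Why: Evans–Saksena hydroxyl-directed reduction, in which the axial tertiary hydroxyl binds boron and delivers hydride to the same face of the C3 ketone, should place the new hydroxyl trans to it (3R in carotenoid numbering) and leave the ester untouched.

Step 4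
Reactants: 6 ethyl (1R,2S,4R)-2,4-dihydroxy-2,6,6-trimethylcyclohexane-1-carboxylate
Product: 7 ethyl (1R,2S,4R)-2,6,6-trimethyl-2,4-bis(triethylsilyloxy)cyclohexane-1-carboxylate
Conditions: Et3SiOTf (2.5 equiv), 2,6-lutidine, CH2Cl2, −78 → 0 °C
Reagents that add atoms: triethylsilyl trifluoromethanesulfonate, CC[Si](CC)(CC)OS(=O)(=O)C(F)(F)F
Why: Silylation with a silyl triflate and a hindered base protects the secondary and the hindered tertiary hydroxyl in one step, which blocks retro-aldol cleavage in the later enolisation.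

Step 5
Reactants: 7 ethyl (1R,2S,4R)-2,6,6-trimethyl-2,4-bis(triethylsilyloxy)cyclohexane-1-carboxylate
Product: 8 [(1S,2S,4R)-2,6,6-trimethyl-2,4-bis(triethylsilyloxy)cyclohexyl]methanol
Conditions: (i-Bu)2AlH (3 equiv), CH2Cl2, −78 → 0 °C
Reagents that add atoms: none
Why: Hydride reduction of the hindered ester to the primary alcohol is standard, and the non-basic aluminium reagent in CH2Cl2 avoids silyl migration.

Step 6
Reactants: 8 [(1S,2S,4R)-2,6,6-trimethyl-2,4-bis(triethylsilyloxy)cyclohexyl]methanol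
Product: 9 (1R,2S,4R)-2,6,6-trimethyl-2,4-bis(triethylsilyloxy)cyclohexane-1-carbaldehyde
Conditions: Dess–Martin periodinane, CH2Cl2, 0 °C → rt
Reagents that add atoms: none
Why: Dess–Martin oxidation gives the C7 aldehyde under near-neutral conditions that spare the β-silyloxy group and both silyl ethers.

Step 7
Reactants: 9 (1R,2S,4R)-2,6,6-trimethyl-2,4-bis(triethylsilyloxy)cyclohexane-1-carbaldehyde
Product: 11 (E)-[(2S,4R)-2,6,6-trimethyl-2,4-bis(triethylsilyloxy)cyclohexylidene]methyl trifluoromethanesulfonate, via potassium enolate 10 (not isolated)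
Conditions: KN(SiMe3)2 (1.05 equiv), 18-crown-6, THF, −78 °C; then PhNTf2, −78 → −20 °C
Reagents that add atoms: N-phenylbis(trifluoromethanesulfonimide), O=S(=O)(N(c1ccccc1)S(=O)(=O)C(F)(F)F)C(F)(F)F
Why: Enolisation of the aldehyde at its only α-hydrogen and O-sulfonylation is the standard route to aldehyde enol triflates, and a crown-separated potassium enolate that cannot chelate the silyl ether is expected to place its oxygen away from the axial C5 silyloxy group, next to the gem-dimethyl carbon, which gives the E triflate and makes C6 trigonal.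

Step 8
Reactants: 11 (E)-[(2S,4R)-2,6,6-trimethyl-2,4-bis(triethylsilyloxy)cyclohexylidene]methyl trifluoromethanesulfonate
Product: 12 (2E)-2-[(2S,4R)-2,6,6-trimethyl-2,4-bis(triethylsilyloxy)cyclohexylidene]acetaldehyde
Conditions: Pd(PPh3)4 (5 mol %), LiCl, CO (1 atm), Bu3SnH (slow addition), THF, 50 °C
Reagents that add atoms: carbon monoxide, [C-]#[O+]
Why: Stille-type reductive carbonylation (oxidative addition of zerovalent palladium into the vinyl C–O bond, CO insertion, hydride transfer from tin) forms the C7–C8 bond with retention of the alkene geometry.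

Step 9
Reactants: 12 (2E)-2-[(2S,4R)-2,6,6-trimethyl-2,4-bis(triethylsilyloxy)cyclohexylidene]acetaldehyde
Product: 13 (2E,4E)-2-methyl-4-[(2S,4R)-2,6,6-trimethyl-2,4-bis(triethylsilyloxy)cyclohexylidene]but-2-enal
Conditions: Ph3P=C(Me)CHO, toluene, 90 °C
Reagents that add atoms: 2-(triphenylphosphoranylidene)propanal, CC(C=O)=P(c1ccccc1)(c1ccccc1)c1ccccc1
Why: Wittig reaction of a stabilised ylide is E-selective and stops after one homologation because the α-methyl dienal is less electrophilic, which sets the trisubstituted C8=C9 alkene.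

**C5 phosphonates**

Step 10
Reactants: 14 (E)-3-methylpent-2-en-4-yn-1-ol
Product: 15 (2E,4E)-3-methyl-5-(tributylstannyl)penta-2,4-dien-1-ol
Conditions: Bu3SnH, PdCl2(PPh3)2 (2 mol %), THF, 0 °C → rt
Reagents that add atoms: tributyltin hydride, CCCC[SnH](CCCC)CCCC
Why: Palladium-catalysed hydrostannation adds syn across the terminal alkyne with tin at the terminal carbon, giving the E vinylstannane (the minor internal regioisomer is removed by chromatography).

Step 11
Reactants: 15 (2E,4E)-3-methyl-5-(tributylstannyl)penta-2,4-dien-1-ol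
Product: 16 tributyl[(1E,3E)-5-bromo-3-methylpenta-1,3-dien-1-yl]stannane
Conditions: CBr4, PPh3, 2,6-lutidine (0.1 equiv), CH2Cl2, 0 °C
Reagents that add atoms: carbon tetrabromide, BrC(Br)(Br)Br
Why: Appel bromination converts the primary allylic alcohol under buffered, non-acidic conditions that avoid protodestannylation.

Step 12
Reactants: 16 tributyl[(1E,3E)-5-bromo-3-methylpenta-1,3-dien-1-yl]stannane
Product: 17 diethyl [(2E,4E)-3-methyl-5-(tributylstannyl)penta-2,4-dien-1-yl]phosphonate
Conditions: P(OEt)3, toluene, 90 °C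
Reagents that add atoms: triethyl phosphite, CCOP(OCC)OCC
Why: Michaelis–Arbuzov reaction of the primary allylic bromide gives the dienylphosphonate by direct substitution.

Step 13
Reactants: 17 diethyl [(2E,4E)-3-methyl-5-(tributylstannyl)penta-2,4-dien-1-yl]phosphonate
Product: 18 diethyl [(2E,4E)-5-iodo-3-methylpenta-2,4-dien-1-yl]phosphonate
Conditions: I2, CH2Cl2, 0 °C
Reagents that add atoms: iodine, II
Why: Iododestannylation is a fast ipso substitution that proceeds with retention of the E geometry.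

Step 14
Reactants: 17 diethyl [(2E,4E)-3-methyl-5-(tributylstannyl)penta-2,4-dien-1-yl]phosphonate; 13 (2E,4E)-2-methyl-4-[(2S,4R)-2,6,6-trimethyl-2,4-bis(triethylsilyloxy)cyclohexylidene]but-2-enal
Product: 20 tributyl{(1E,3E,5E,7E,9E)-3,7-dimethyl-9-[(2S,4R)-2,6,6-trimethyl-2,4-bis(triethylsilyloxy)cyclohexylidene]nona-1,3,5,7-tetraen-1-yl}stannane, via α-sodio phosphonate 19 (not isolated)
Conditions: NaN(SiMe3)2, THF, −78 °C; then 13, −78 → 0 °C
Reagents that add atoms: none
Why: Horner–Wadsworth–Emmons olefination of the dienal with the allylic phosphonate anion reacts at the α-carbon and is E-selective for the new disubstituted C10=C11 alkene.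

**Ring A half**

Step 15
Reactants: 21 (4R,6R)-4-hydroxy-2,2,6-trimethylcyclohexan-1-one (actinol)
Product: 22 (4R,6R)-4-[(tert-butyldimethylsilyl)oxy]-2,2,6-trimethylcyclohexan-1-one
Conditions: t-BuMe2SiCl, imidazole, DMF, rt
Reagents that add atoms: tert-butyldimethylsilyl chloride, CC(C)(C)[Si](C)(C)Cl
Why: Standard silylation of the secondary hydroxyl, which carries the C3' stereocentre from the chiral pool.

Step 16
Reactants: 22 (4R,6R)-4-[(tert-butyldimethylsilyl)oxy]-2,2,6-trimethylcyclohexan-1-one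
Product: 24 (4S)-4-[(tert-butyldimethylsilyl)oxy]-2,6,6-trimethylcyclohex-2-en-1-one, via trimethylsilyl enol ether 23 (not isolated)
Conditions: LiN(i-Pr)2, THF, −78 °C; Me3SiCl, −78 °C → rt; then Pd(OAc)2 (10 mol %), O2 (1 atm), DMSO, rt
Reagents that add atoms: none
Why: Saegusa–Ito dehydrogenation (Larock aerobic variant) of the only possible silyl enol ether should give the endocyclic trisubstituted enone, the C4'=C5' alkene of ring A, without touching the silyloxy stereocentre.

Step 17
Reactants: 24 (4S)-4-[(tert-butyldimethylsilyl)oxy]-2,6,6-trimethylcyclohex-2-en-1-one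
Product: 25 (4S)-4-[(tert-butyldimethylsilyl)oxy]-1-ethynyl-2,6,6-trimethylcyclohex-2-en-1-ol (C1 epimers)
Conditions: HC≡CMgBr, THF, 0 °C → rt
Reagents that add atoms: ethynylmagnesium bromide, C#C[Mg]Br
Why: 1,2-Addition of a small alkynyl Grignard reagent to the hindered enone carbonyl is well precedented for 2,6,6-trimethylcyclohexenones, and the new carbinol configuration is irrelevant because this carbon becomes trigonal in step 18.

Step 18
Reactants: 25 (4S)-4-[(tert-butyldimethylsilyl)oxy]-1-ethynyl-2,6,6-trimethylcyclohex-2-en-1-ol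
Product: 26 (2E)-2-[(4S)-4-[(tert-butyldimethylsilyl)oxy]-2,6,6-trimethylcyclohex-2-en-1-ylidene]acetaldehyde
Conditions: MoO2(acac)2 (1 mol %), AuCl(PPh3) (1 mol %), AgOTf (1 mol %), toluene, rt
Reagents that add atoms: none
Why: Meyer–Schuster rearrangement (1,3-shift of the hydroxyl to the alkyne terminus and tautomerisation) gives the cyclohexylidene acetaldehyde, and the E isomer is expected because the formyl-bearing carbon avoids the in-plane C5' methyl.

Step 19
Reactants: 26 (2E)-2-[(4S)-4-[(tert-butyldimethylsilyl)oxy]-2,6,6-trimethylcyclohex-2-en-1-ylidene]acetaldehyde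
Product: 27 (2E,4E)-4-[(4S)-4-[(tert-butyldimethylsilyl)oxy]-2,6,6-trimethylcyclohex-2-en-1-ylidene]-2-methylbut-2-enal
Conditions: Ph3P=C(Me)CHO, toluene, 90 °C
Reagents that add atoms: 2-(triphenylphosphoranylidene)propanal, CC(C=O)=P(c1ccccc1)(c1ccccc1)c1ccccc1
Why: E-selective Wittig reaction of the stabilised ylide, as in step 9, sets the C8'=C9' alkene.

Step 20
Reactants: 18 diethyl [(2E,4E)-5-iodo-3-methylpenta-2,4-dien-1-yl]phosphonate; 27 (2E,4E)-4-[(4S)-4-[(tert-butyldimethylsilyl)oxy]-2,6,6-trimethylcyclohex-2-en-1-ylidene]-2-methylbut-2-enal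
Product: 29 tert-butyl({(1S,4E)-4-[(2E,4E,6E,8E)-9-iodo-3,7-dimethylnona-2,4,6,8-tetraen-1-ylidene]-3,5,5-trimethylcyclohex-2-en-1-yl}oxy)dimethylsilane, via α-sodio phosphonate 28 (not isolated)
Conditions: NaN(SiMe3)2, THF, −78 °C; then 27, −78 → 0 °C
Reagents that add atoms: none
Why: E-selective Horner–Wadsworth–Emmons olefination, as in step 14, forms C10'=C11' and the vinyl iodide is inert to the stabilised carbanion at low temperature.

**Union**

Step 21
Reactants: 29 ring A C20 iodide; 20 ring B C20 stannane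
Product: 30 (3R,5S,3'S,6E,6'E)-3'-(tert-butyldimethylsilyloxy)-3,5-bis(triethylsilyloxy)-4',5-retro-β,β-carotene (all-E)
Conditions: Pd2(dba)3 (5 mol %), AsPh3 (20 mol %), NMP, rt, dark
Reagents that add atoms: none
Why: Stille coupling of an alkenyl iodide with an alkenylstannane under ligand-accelerated conditions forms the central C15–C15' single bond at room temperature with retention of both alkene geometries.

Step 22
Reactants: 30 tris-silyl ether of the target
Product: 31 (3R,5S,3'S,6E,6'E)-4',5-retro-β,β-carotene-3,5,3'-triol (all-E; the target)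
Conditions: Bu4NF, THF, 0 °C → rt, dark
Reagents that add atoms: none
Why: Fluoride-mediated desilylation removes all three silyl ethers without acid, which the tertiary allylic carbinol and the polyene would not tolerate.

**Compound list**

1 | ethyl acetoacetate | CCOC(=O)CC(C)=O | starting material
2 | acetone | CC(C)=O | starting material
3 | ethyl 2-acetyl-3-methylbut-2-enoate | CCOC(=O)C(C(C)=O)=C(C)C | intermediate
4 | ethyl 2-acetyl-3,3-dimethyl-5-oxohexanoate (racemic, stereolabile; not isolated) | CCOC(=O)C(C(C)=O)C(C)(C)CC(C)=O | intermediate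
5 | ethyl (1R,2S)-2-hydroxy-2,6,6-trimethyl-4-oxocyclohexane-1-carboxylate (hydroxyl cis to ester) | CCOC(=O)[C@@H]1C(C)(C)CC(=O)C[C@]1(C)O | intermediate
6 | ethyl (1R,2S,4R)-2,4-dihydroxy-2,6,6-trimethylcyclohexane-1-carboxylate (hydroxyls trans) | CCOC(=O)[C@@H]1C(C)(C)C[C@@H](O)C[C@]1(C)O | intermediate
7 | ethyl (1R,2S,4R)-2,6,6-trimethyl-2,4-bis(triethylsilyloxy)cyclohexane-1-carboxylate | CCOC(=O)[C@@H]1C(C)(C)C[C@@H](O[Si](CC)(CC)CC)C[C@]1(C)O[Si](CC)(CC)CC | intermediate
8 | [(1S,2S,4R)-2,6,6-trimethyl-2,4-bis(triethylsilyloxy)cyclohexyl]methanol | OC[C@@H]1C(C)(C)C[C@@H](O[Si](CC)(CC)CC)C[C@]1(C)O[Si](CC)(CC)CC | intermediate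
9 | (1R,2S,4R)-2,6,6-trimethyl-2,4-bis(triethylsilyloxy)cyclohexane-1-carbaldehyde | O=C[C@@H]1C(C)(C)C[C@@H](O[Si](CC)(CC)CC)C[C@]1(C)O[Si](CC)(CC)CC | intermediate
10 | potassium (E)-[(2S,4R)-2,6,6-trimethyl-2,4-bis(triethylsilyloxy)cyclohexylidene]methanolate (not isolated) | [K+].[O-]/C=C1\C(C)(C)C[C@@H](O[Si](CC)(CC)CC)C[C@]1(C)O[Si](CC)(CC)CC | intermediate
11 | (E)-[(2S,4R)-2,6,6-trimethyl-2,4-bis(triethylsilyloxy)cyclohexylidene]methyl trifluoromethanesulfonate | FC(F)(F)S(=O)(=O)O/C=C1\C(C)(C)C[C@@H](O[Si](CC)(CC)CC)C[C@]1(C)O[Si](CC)(CC)CC | intermediate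
12 | (2E)-2-[(2S,4R)-2,6,6-trimethyl-2,4-bis(triethylsilyloxy)cyclohexylidene]acetaldehyde | O=C/C=C1\C(C)(C)C[C@@H](O[Si](CC)(CC)CC)C[C@]1(C)O[Si](CC)(CC)CC | intermediate
13 | (2E,4E)-2-methyl-4-[(2S,4R)-2,6,6-trimethyl-2,4-bis(triethylsilyloxy)cyclohexylidene]but-2-enal | O=C/C(C)=C/C=C1\C(C)(C)C[C@@H](O[Si](CC)(CC)CC)C[C@]1(C)O[Si](CC)(CC)CC | intermediate
14 | (E)-3-methylpent-2-en-4-yn-1-ol | OC/C=C(C)/C#C | starting material
15 | (2E,4E)-3-methyl-5-(tributylstannyl)penta-2,4-dien-1-ol | OC/C=C(C)/C=C/[Sn](CCCC)(CCCC)CCCC | intermediate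
16 | tributyl[(1E,3E)-5-bromo-3-methylpenta-1,3-dien-1-yl]stannane | BrC/C=C(C)/C=C/[Sn](CCCC)(CCCC)CCCC | intermediate
17 | diethyl [(2E,4E)-3-methyl-5-(tributylstannyl)penta-2,4-dien-1-yl]phosphonate | CCOP(=O)(OCC)C/C=C(C)/C=C/[Sn](CCCC)(CCCC)CCCC | intermediate
18 | diethyl [(2E,4E)-5-iodo-3-methylpenta-2,4-dien-1-yl]phosphonate | CCOP(=O)(OCC)C/C=C(C)/C=C/I | intermediate
19 | sodium salt (α-carbanion) of phosphonate 17 (not isolated) | [Na+].CCOP(=O)(OCC)[CH-]/C=C(C)/C=C/[Sn](CCCC)(CCCC)CCCC | intermediate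
20 | tributyl{(1E,3E,5E,7E,9E)-3,7-dimethyl-9-[(2S,4R)-2,6,6-trimethyl-2,4-bis(triethylsilyloxy)cyclohexylidene]nona-1,3,5,7-tetraen-1-yl}stannane | CCCC[Sn](CCCC)(CCCC)/C=C/C(C)=C/C=C/C(C)=C/C=C1\C(C)(C)C[C@@H](O[Si](CC)(CC)CC)C[C@]1(C)O[Si](CC)(CC)CC | intermediate
21 | (4R,6R)-4-hydroxy-2,2,6-trimethylcyclohexan-1-one (actinol; hydroxyl trans to the 6-methyl) | C[C@@H]1C[C@@H](O)CC(C)(C)C1=O | starting material
22 | (4R,6R)-4-[(tert-butyldimethylsilyl)oxy]-2,2,6-trimethylcyclohexan-1-one | C[C@@H]1C[C@@H](O[Si](C)(C)C(C)(C)C)CC(C)(C)C1=O | intermediate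
23 | tert-butyldimethyl{[(1R)-3,5,5-trimethyl-4-(trimethylsilyloxy)cyclohex-3-en-1-yl]oxy}silane (not isolated) | CC1=C(O[Si](C)(C)C)C(C)(C)C[C@H](O[Si](C)(C)C(C)(C)C)C1 | intermediate
24 | (4S)-4-[(tert-butyldimethylsilyl)oxy]-2,6,6-trimethylcyclohex-2-en-1-one | CC1=C[C@@H](O[Si](C)(C)C(C)(C)C)CC(C)(C)C1=O | intermediate
25 | (4S)-4-[(tert-butyldimethylsilyl)oxy]-1-ethynyl-2,6,6-trimethylcyclohex-2-en-1-ol (C1 epimers) | CC1=C[C@@H](O[Si](C)(C)C(C)(C)C)CC(C)(C)C1(O)C#C | intermediate
26 | (2E)-2-[(4S)-4-[(tert-butyldimethylsilyl)oxy]-2,6,6-trimethylcyclohex-2-en-1-ylidene]acetaldehyde | CC1=C[C@@H](O[Si](C)(C)C(C)(C)C)CC(C)(C)\C1=C/C=O | intermediate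
27 | (2E,4E)-4-[(4S)-4-[(tert-butyldimethylsilyl)oxy]-2,6,6-trimethylcyclohex-2-en-1-ylidene]-2-methylbut-2-enal | CC1=C[C@@H](O[Si](C)(C)C(C)(C)C)CC(C)(C)\C1=C/C=C(C)/C=O | intermediate
28 | sodium salt (α-carbanion) of phosphonate 18 (not isolated) | [Na+].CCOP(=O)(OCC)[CH-]/C=C(C)/C=C/I | intermediate
29 | tert-butyl({(1S,4E)-4-[(2E,4E,6E,8E)-9-iodo-3,7-dimethylnona-2,4,6,8-tetraen-1-ylidene]-3,5,5-trimethylcyclohex-2-en-1-yl}oxy)dimethylsilane | CC1=C[C@@H](O[Si](C)(C)C(C)(C)C)CC(C)(C)\C1=C/C=C(C)/C=C/C=C(C)/C=C/I | intermediate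
30 | (3R,5S,3'S,6E,6'E)-3'-(tert-butyldimethylsilyloxy)-3,5-bis(triethylsilyloxy)-4',5-retro-β,β-carotene (all-E) | CC1=C[C@@H](O[Si](C)(C)C(C)(C)C)CC(C)(C)\C1=C/C=C(C)/C=C/C=C(C)/C=C/C=C/C(C)=C/C=C/C(C)=C/C=C1\C(C)(C)C[C@@H](O[Si](CC)(CC)CC)C[C@]1(C)O[Si](CC)(CC)CC | intermediate
31 | (3R,5S,3'S,6E,6'E)-4',5-retro-β,β-carotene-3,5,3'-triol (all-E): ring A (4S)-4-hydroxy-2,6,6-trimethylcyclohex-2-en-1-ylidene, ring B (2S,4R)-2,4-dihydroxy-2,6,6-trimethylcyclohexylidene | CC1=C[C@@H](O)CC(C)(C)\C1=C/C=C(C)/C=C/C=C(C)/C=C/C=C/C(C)=C/C=C/C(C)=C/C=C1\C(C)(C)C[C@@H](O)C[C@]1(C)O | target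

**Step count and risks**

Total: 22 steps. Longest linear sequence: 12 steps (steps 1–9, 14, 21, 22).

Steps most likely to fail:

1. Step 2 (proposed new method). The enamine may add too slowly to the fully substituted alkene carbon, proline may be captured as an enamino ester, the ketol may dehydrate, or the enantioselection may be low (a reversed sense alone would be met with (R)-proline). The fallback uses known chemistry, sets out from 3 and comes back at 6. TiCl4-mediated Mukaiyama–Michael addition of 2-(trimethylsilyloxy)propene to 3 (CH2Cl2, −78 °C) gives diketo ester 4, now isolated. Pyrrolidinium acetate (cat., rt) closes it to racemic ethyl (1R*,2S*)-2-hydroxy-2,6,6-trimethyl-4-oxocyclohexane-1-carboxylate F1. Me4NBH(OAc)3 then gives racemic ethyl (1R*,2S*,4R*)-2,4-dihydroxy-2,6,6-trimethylcyclohexane-1-carboxylate F2. Esterification of the secondary hydroxyl with (S)-O-methylmandelic acid (DCC, DMAP) and separation of the two diastereomers gives ethyl (1R,2S,4R)-2-hydroxy-4-{[(2S)-2-methoxy-2-phenylacetyl]oxy}-2,6,6-trimethylcyclohexane-1-carboxylate F3. K2CO3 in EtOH releases 6.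

2. Step 7. The enolate may lose the tertiary silyloxy group by β-elimination (the axial C5–O bond is aligned with the enolate π system), deprotonation of the hindered C6–H may be slow, or the enol triflate geometry may be poorly controlled. The fallback gives up kinetic control in favour of separation and recycling; it sets out from 9 and comes back at 12. Non-basic O-triflation of 9 (Tf2O, 2,6-di-tert-butyl-4-methylpyridine, CH2Cl2) gives 11 mixed with (Z)-[(2S,4R)-2,6,6-trimethyl-2,4-bis(triethylsilyloxy)cyclohexylidene]methyl trifluoromethanesulfonate F4. The mixture is formylated as in step 8. (2Z)-2-[(2S,4R)-2,6,6-trimethyl-2,4-bis(triethylsilyloxy)cyclohexylidene]acetaldehyde F5 is separated from 12 by chromatography and re-equilibrated with catalytic I2 in daylight, and 12 is collected again from the resulting mixture.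

3. Step 18. The doubly activated tertiary alcohol may ionise, leading to allylic transposition into the ring or to elimination instead of the shift to the alkyne terminus, and E/Z mixtures are possible. The fallback sets out from 24 and comes back at 26. LiC≡COEt (from ethoxyacetylene and n-BuLi) adds to 24 to give (4S)-4-[(tert-butyldimethylsilyl)oxy]-1-(ethoxyethynyl)-2,6,6-trimethylcyclohex-2-en-1-ol F6. This electron-rich ynol ether rearranges under much milder catalysis (Sc(OTf)3, CH2Cl2/EtOH) to ethyl (2E)-2-[(4S)-4-[(tert-butyldimethylsilyl)oxy]-2,6,6-trimethylcyclohex-2-en-1-ylidene]acetate F7. (i-Bu)2AlH gives (2E)-2-[(4S)-4-[(tert-butyldimethylsilyl)oxy]-2,6,6-trimethylcyclohex-2-en-1-ylidene]ethan-1-ol F8, and MnO2 oxidises it to 26.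

Further compounds
F1 | step 2 | racemic ethyl (1R*,2S*)-2-hydroxy-2,6,6-trimethyl-4-oxocyclohexane-1-carboxylate | CCOC(=O)C1C(C)(C)CC(=O)CC1(C)O
F2 | step 2 | racemic ethyl (1R*,2S*,4R*)-2,4-dihydroxy-2,6,6-trimethylcyclohexane-1-carboxylate | CCOC(=O)C1C(C)(C)CC(O)CC1(C)O
F3 | step 2 | ethyl (1R,2S,4R)-2-hydroxy-4-{[(2S)-2-methoxy-2-phenylacetyl]oxy}-2,6,6-trimethylcyclohexane-1-carboxylate | CCOC(=O)[C@@H]1C(C)(C)C[C@@H](OC(=O)[C@@H](OC)c2ccccc2)C[C@]1(C)O
F4 | step 7 | (Z)-[(2S,4R)-2,6,6-trimethyl-2,4-bis(triethylsilyloxy)cyclohexylidene]methyl trifluoromethanesulfonate | FC(F)(F)S(=O)(=O)O\C=C1\C(C)(C)C[C@@H](O[Si](CC)(CC)CC)C[C@]1(C)O[Si](CC)(CC)CC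
F5 | step 7 | (2Z)-2-[(2S,4R)-2,6,6-trimethyl-2,4-bis(triethylsilyloxy)cyclohexylidene]acetaldehyde | O=C\C=C1\C(C)(C)C[C@@H](O[Si](CC)(CC)CC)C[C@]1(C)O[Si](CC)(CC)CC
F6 | step 18 | (4S)-4-[(tert-butyldimethylsilyl)oxy]-1-(ethoxyethynyl)-2,6,6-trimethylcyclohex-2-en-1-ol (C1 epimers) | CC1=C[C@@H](O[Si](C)(C)C(C)(C)C)CC(C)(C)C1(O)C#COCC
F7 | step 18 | ethyl (2E)-2-[(4S)-4-[(tert-butyldimethylsilyl)oxy]-2,6,6-trimethylcyclohex-2-en-1-ylidene]acetate | CC1=C[C@@H](O[Si](C)(C)C(C)(C)C)CC(C)(C)\C1=C/C(=O)OCC
F8 | step 18 | (2E)-2-[(4S)-4-[(tert-butyldimethylsilyl)oxy]-2,6,6-trimethylcyclohex-2-en-1-ylidene]ethan-1-ol | CC1=C[C@@H](O[Si](C)(C)C(C)(C)C)CC(C)(C)\C1=C/CO
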